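**Retrosynthetic overview**

1. Target 20 ⇐ bis-silyl ether 19. The 15,16-olide of 19 ⇐ the 3-furyl group of 16 by sensitized photooxygenation (singlet-oxygen [4+2]; makes the C15=O and C16–O bonds) and NaBH4. This is the key step: the furan carries the side chain through all the base chemistry and is turned into the lactone late.
2. 3α-Angelate and 2β-oxygen ⇐ 3-ketone 9, by enolate hydroxylation at C2 and β-face hydride delivery at C3. Both are steered by the axial methyls on C10 and C4.
3. C4 (β-CH2O, α-CH3) ⇐ β-keto aldehyde 6 by deformylative hydroxymethylation. C19 leaves as formate and C18 enters anti to C20, which forms the C4–C18 bond and inverts C4 relative to andrographolide.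
4. Furan diol 5 ⇐ andrographolide 1, by reductive 1,3-transposition of the 14-acetate and i-Bu2AlH reduction/aromatization.
5. Ring order: the trans-decalin (C5, C9, C10, exocyclic alkene) is bought in 1. The lactone is converted to the furan ring in step 3, and the butenolide ring is re-formed last, in step 9.

Assumption: labdane numbering is used; α/β are absolute faces in the andrographolide series (5βH, 9βH, 10α-methyl), so the target is 3α-angeloyloxy-2β,18-dihydroxylabda-8(17),13-dien-15,16-olide, (2S,3S,4S,5S,9R,10S), with the ester read as (Z)-2-methylbut-2-enoate; andrographolide and angelic acid are bought.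

**Route**

Step 1
Reactants: 1 andrographolide
Product: 2 3,14,19-tri-O-acetylandrographolide
Conditions: Ac2O, pyridine, DMAP (cat.), CH2Cl2, 0 °C → rt
Reagents that add atoms: acetic anhydride, CC(=O)OC(C)=O
Why: Exhaustive O-acylation (nucleophilic catalysis) turns the allylic C14 hydroxyl into a leaving group and masks the 3,19-diol without touching any stereocenter.

Step 2
Reactants: 2 3,14,19-tri-O-acetylandrographolide
Product: 3 3,19-di-O-acetyl-14-deoxyandrographolide (saturated C11–C12, endocyclic C13=C14 butenolide with the carbonyl at C16)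
Conditions: NaBH4, MeOH/THF, 0 °C
Reagents that add atoms: none
Why: Conjugate hydride addition at C12 of the alkylidene lactone followed by E1cB loss of the C14 acetate (reductive 1,3-transposition, SN2′-type) gives the α-alkyl butenolide and removes the C14 stereocenter.

Step 3
Reactants: 3 3,19-di-O-acetyl-14-deoxyandrographolide
Product: 5 15,16-epoxylabda-8(17),13(16),14-triene-3α,19-diol (3-furyl side chain; 4α-CH2OH axial, 4β-CH3), via lactol triol 4 (not isolated)
Conditions: i-Bu2AlH (excess), CH2Cl2, −78 → −20 °C; then 1 M HCl, THF, rt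
Reagents that add atoms: none
Why: Hydride reduction of the butenolide to the lactol (both acetates are cleaved as well) and acid-promoted 1,4-dehydration aromatizes it to the 3-substituted furan (butenolide-to-furan reduction), a base-stable mask for the lactone.

Step 4
Reactants: 5 15,16-epoxylabda-8(17),13(16),14-triene-3α,19-diol
Product: 6 3-oxo-15,16-epoxylabda-8(17),13(16),14-trien-19-al (4α-CHO, 4β-CH3)
Conditions: Dess–Martin periodinane, pyridine, CH2Cl2, 0 °C → rt
Reagents that add atoms: none
Why: Dess–Martin oxidation of the secondary and the neopentyl primary alcohol gives a β-keto aldehyde that cannot enolise between the carbonyls, so C4 keeps its configuration and the furan and alkene are untouched.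

Step 5
Reactants: 6 3-oxo-15,16-epoxylabda-8(17),13(16),14-trien-19-al
Product: 9 18-(tert-butyldimethylsilyloxy)-15,16-epoxylabda-8(17),13(16),14-trien-3-one (4β-CH2OTBS equatorial, 4α-CH3 axial), via lithium enolate 7 (not isolated), via lithium aldolate 8 (not isolated)
Conditions: LiOEt (1.05 equiv, 1.0 M in THF), THF, 0 °C → rt; CH2O (monomer in THF, 1.5 equiv), −78 °C; TBSOTf (1.6 equiv), −78 → 0 °C
Reagents that add atoms: formaldehyde, C=O; tert-butyldimethylsilyl trifluoromethanesulfonate, CC(C)(C)[Si](C)(C)OS(=O)(=O)C(F)(F)F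
Why: Proposed new method: ethoxide adds to the non-enolisable, highly electrophilic formyl group and the hemiacetal alkoxide undergoes retro-Claisen C4–C19 cleavage (ethyl formate leaves) to give only the tetrasubstituted C3=C4 lithium enolate, which monomeric formaldehyde attacks on the β face, anti to the axial C20 methyl that blocks the α face, so the new carbon C18 ends equatorial and C4 is inverted relative to andrographolide before the aldolate is silylated; the closest known chemistry is base-mediated deformylation of α-formyl ketones, alkoxide-triggered retro-Claisen enolate generation in deacylative allylation, and Stork trapping of regiospecific enolates with formaldehyde (aldol).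

Step 6
Reactants: 9 18-(tert-butyldimethylsilyloxy)-15,16-epoxylabda-8(17),13(16),14-trien-3-one
Product: 12 2β,18-bis(tert-butyldimethylsilyloxy)-15,16-epoxylabda-8(17),13(16),14-trien-3-one, via potassium enolate 10 (not isolated), via potassium alkoxide 11 (not isolated)
Conditions: KN(SiMe3)2, THF, −78 °C; (±)-2-(phenylsulfonyl)-3-phenyloxaziridine, −78 °C; TBSOTf, −78 → −40 °C
Reagents that add atoms: (±)-trans-2-(phenylsulfonyl)-3-phenyloxaziridine, O=S(=O)(c1ccccc1)N1OC1c1ccccc1; tert-butyldimethylsilyl trifluoromethanesulfonate, CC(C)(C)[Si](C)(C)OS(=O)(=O)C(F)(F)F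
Why: Only C2 can be enolised, and electrophilic hydroxylation of the potassium enolate by the racemic N-sulfonyloxaziridine (Davis oxidation) comes from the β face because the α face of C2 is blocked by the two axial methyls on C10 and C4, giving the equatorial 2β-oxygen, which is silylated in the same flask.

Step 7
Reactants: 12 2β,18-bis(tert-butyldimethylsilyloxy)-15,16-epoxylabda-8(17),13(16),14-trien-3-one
Product: 13 2β,18-bis(tert-butyldimethylsilyloxy)-15,16-epoxylabda-8(17),13(16),14-trien-3α-ol
Conditions: NaBH4, MeOH/THF, −20 °C; AcOH quench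
Reagents that add atoms: none
Why: Substrate-controlled carbonyl reduction in which hydride is delivered axially from the β face (the α face of C3 is screened by the axial 4α-methyl), giving the equatorial 3α-alcohol trans to the 2β-silyloxy group, as in 4,4-disubstituted 3-oxo terpenoids.

Step 8
Reactants: 13 2β,18-bis(tert-butyldimethylsilyloxy)-15,16-epoxylabda-8(17),13(16),14-trien-3α-ol; 14 angelic acid [(Z)-2-methylbut-2-enoic acid]
Product: 16 3α-angeloyloxy-2β,18-bis(tert-butyldimethylsilyloxy)-15,16-epoxylabda-8(17),13(16),14-triene, via mixed anhydride 15 (not isolated)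
Conditions: 14, 2,4,6-Cl3C6H2COCl, Et3N, toluene, rt; then 13, 80 °C
Reagents that add atoms: none
Why: Acylation of the hindered alcohol by the preformed angelic 2,4,6-trichlorobenzoic mixed anhydride (Yamaguchi-type esterification without DMAP) avoids the conjugate-addition pathway that isomerises angelates to tiglates, so the Z geometry is kept.

Step 9
Reactants: 16 3α-angeloyloxy-2β,18-bis(tert-butyldimethylsilyloxy)-15,16-epoxylabda-8(17),13(16),14-triene
Product: 19 3α-angeloyloxy-2β,18-bis(tert-butyldimethylsilyloxy)labda-8(17),13-dien-15,16-olide, via furan endoperoxide 17 (not isolated), via hydroxybutenolide 18 (not isolated)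
Conditions: O2, tetraphenylporphyrin (1 mol%), i-Pr2NEt, CH2Cl2, −78 °C, visible light (>500 nm); then NaBH4, EtOH, 0 °C; then 1 M HCl
Reagents that add atoms: dioxygen, O=O
Why: Sensitized photooxygenation in which singlet oxygen adds [4+2] to the furan (far faster than the ene reaction with the 1,1-disubstituted alkene or the electron-poor angelate), the hindered amine removes the less hindered C15–H of the endoperoxide (Kornblum–DeLaMare fragmentation with Kernan–Faulkner regiochemistry) to place the carbonyl at C15, and NaBH4 reduces the C16 lactol through its open aldehyde so that acidification closes the 15,16-olide.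

Step 10
Reactants: 19 3α-angeloyloxy-2β,18-bis(tert-butyldimethylsilyloxy)labda-8(17),13-dien-15,16-olide
Product: 20 3α-angeloyloxy-2β,18-dihydroxylabda-8(17),13-dien-15,16-olide (target)
Conditions: HF·pyridine, pyridine/THF, 0 °C → rt
Reagents that add atoms: none
Why: Fluoride-mediated desilylation of both silyl ethers under buffered acidic conditions (no alkoxide, hence no 3→2 acyl shift) releases the target with all six stereocenters in place.

**Compound list**

1 | andrographolide | C=C1CC[C@H]2[C@@](C)(CC[C@@H](O)[C@@]2(C)CO)[C@@H]1C/C=C/3\[C@@H](COC3=O)O | starting material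
2 | 3,14,19-tri-O-acetylandrographolide | C=C1CC[C@H]2[C@@](C)(CC[C@@H](OC(C)=O)[C@@]2(C)COC(C)=O)[C@@H]1C/C=C/3\[C@@H](COC3=O)OC(C)=O | intermediate
3 | 3,19-di-O-acetyl-14-deoxyandrographolide | C=C1CC[C@H]2[C@@](C)(CC[C@@H](OC(C)=O)[C@@]2(C)COC(C)=O)[C@@H]1CCC1=CCOC1=O | intermediate
4 | lactol triol (16-hydroxy-15,16-epoxylabda-8(17),13-diene-3α,19-diol, lactol epimers) | C=C1CC[C@H]2[C@@](C)(CC[C@@H](O)[C@@]2(C)CO)[C@@H]1CCC1=CCOC1O | intermediate (not isolated)
5 | 15,16-epoxylabda-8(17),13(16),14-triene-3α,19-diol | C=C1CC[C@H]2[C@@](C)(CC[C@@H](O)[C@@]2(C)CO)[C@@H]1CCc1ccoc1 | intermediate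
6 | 3-oxo-15,16-epoxylabda-8(17),13(16),14-trien-19-al | C=C1CC[C@H]2[C@@](C)(CCC(=O)[C@@]2(C)C=O)[C@@H]1CCc1ccoc1 | intermediate
7 | lithium enolate (C3=C4) of the 19-nor-3-ketone | C=C1CC[C@H]2[C@@](C)(CCC([O-])=C2C)[C@@H]1CCc1ccoc1.[Li+] | intermediate (not isolated)
8 | lithium aldolate (4β-CH2OLi, 4α-CH3, 3-oxo) | C=C1CC[C@H]2[C@@](C)(CCC(=O)[C@]2(C)C[O-])[C@@H]1CCc1ccoc1.[Li+] | intermediate (not isolated)
9 | 18-(tert-butyldimethylsilyloxy)-15,16-epoxylabda-8(17),13(16),14-trien-3-one | C=C1CC[C@H]2[C@@](C)(CCC(=O)[C@]2(C)CO[Si](C)(C)C(C)(C)C)[C@@H]1CCc1ccoc1 | intermediate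
10 | potassium enolate (C2=C3) of 9 | C=C1CC[C@H]2[C@@](C)(CC=C([O-])[C@]2(C)CO[Si](C)(C)C(C)(C)C)[C@@H]1CCc1ccoc1.[K+] | intermediate (not isolated)
11 | potassium 2β-alkoxide of the 2β-hydroxy-3-ketone | C=C1CC[C@H]2[C@@](C)(C[C@H]([O-])C(=O)[C@]2(C)CO[Si](C)(C)C(C)(C)C)[C@@H]1CCc1ccoc1.[K+] | intermediate (not isolated)
12 | 2β,18-bis(tert-butyldimethylsilyloxy)-15,16-epoxylabda-8(17),13(16),14-trien-3-one | C=C1CC[C@H]2[C@@](C)(C[C@H](O[Si](C)(C)C(C)(C)C)C(=O)[C@]2(C)CO[Si](C)(C)C(C)(C)C)[C@@H]1CCc1ccoc1 | intermediate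
13 | 2β,18-bis(tert-butyldimethylsilyloxy)-15,16-epoxylabda-8(17),13(16),14-trien-3α-ol | C=C1CC[C@H]2[C@@](C)(C[C@H](O[Si](C)(C)C(C)(C)C)[C@@H](O)[C@]2(C)CO[Si](C)(C)C(C)(C)C)[C@@H]1CCc1ccoc1 | intermediate
14 | angelic acid, (Z)-2-methylbut-2-enoic acid | C/C=C(/C)C(=O)O | starting material
15 | angelic 2,4,6-trichlorobenzoic anhydride | C/C=C(/C)C(=O)OC(=O)c1c(Cl)cc(Cl)cc1Cl | intermediate (not isolated)
16 | 3α-angeloyloxy-2β,18-bis(tert-butyldimethylsilyloxy)-15,16-epoxylabda-8(17),13(16),14-triene | C=C1CC[C@H]2[C@@](C)(C[C@H](O[Si](C)(C)C(C)(C)C)[C@@H](OC(=O)/C(C)=C\C)[C@]2(C)CO[Si](C)(C)C(C)(C)C)[C@@H]1CCc1ccoc1 | intermediate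
17 | furan 2,5-endoperoxide of 16 (both faces) | C=C1CC[C@H]2[C@@](C)(C[C@H](O[Si](C)(C)C(C)(C)C)[C@@H](OC(=O)/C(C)=C\C)[C@]2(C)CO[Si](C)(C)C(C)(C)C)[C@@H]1CCC1=CC2OOC1O2 | intermediate (not isolated)
18 | 16-hydroxy-15,16-olide (γ-hydroxybutenolide, lactol epimers) | C=C1CC[C@H]2[C@@](C)(C[C@H](O[Si](C)(C)C(C)(C)C)[C@@H](OC(=O)/C(C)=C\C)[C@]2(C)CO[Si](C)(C)C(C)(C)C)[C@@H]1CCC1=CC(=O)OC1O | intermediate (not isolated)
19 | 3α-angeloyloxy-2β,18-bis(tert-butyldimethylsilyloxy)labda-8(17),13-dien-15,16-olide | C=C1CC[C@H]2[C@@](C)(C[C@H](O[Si](C)(C)C(C)(C)C)[C@@H](OC(=O)/C(C)=C\C)[C@]2(C)CO[Si](C)(C)C(C)(C)C)[C@@H]1CCC1=CC(=O)OC1 | intermediate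
20 | 3α-angeloyloxy-2β,18-dihydroxylabda-8(17),13-dien-15,16-olide | C=C1CC[C@H]2[C@@](C)(C[C@H](O)[C@@H](OC(=O)/C(C)=C\C)[C@]2(C)CO)[C@@H]1CCC1=CC(=O)OC1 | target

**Step count and risks**

Total step count: 10. Longest linear sequence: 10 steps from andrographolide 1 (angelic acid 14 enters in step 8).

The three steps most likely to fail:

Step 5, the proposed new step. The lithium hemiacetal may fragment incompletely, proton transfer may scramble the enolate to C2, and ethyl formate may formylate the aldolate. The fallback uses known chemistry and sets out from 6. K2CO3 in MeOH removes the formyl group and gives the 19-nor-3-ketone F1 with an equatorial 4β-methyl. TMSCl/NaI/Et3N in MeCN gives the more substituted C3=C4 trimethylsilyl enol ether F2. A Mukaiyama aldol with aqueous formaldehyde and Yb(OSO2CF3)3 (10 mol%) in THF gives the 18-hydroxy-3-ketone F3 by the same β-face attack. TBSCl/imidazole in DMF then comes back to the route at 9.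

Step 8, acylation of a hindered alcohol flanked by a quaternary carbon and a silyl ether, with the risk of low conversion or Z→E isomerisation. The fallback builds the angelate on the molecule and sets out from 13. DCC-mediated acylation with 2-[bis(2,2,2-trifluoroethoxy)phosphoryl]propanoic acid, a small sp3 acyl donor that reacts through its ketene, gives the phosphonopropanoate ester F4 as a mixture of α-epimers. KN(SiMe3)2/18-crown-6 and then acetaldehyde at −78 °C (Still–Gennari olefination) forms the Z-2-methylbut-2-enoate and comes back to the route at 16.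

Step 9, late photooxygenation in the presence of the exocyclic alkene, where regiocontrol depends on the base-mediated fragmentation. The fallback is non-photochemical and sets out from 16. C–H borylation with bis(pinacolato)diboron, catalysed by [Ir(OMe)(C8H12)]2 and 4,4′-di-tert-butyl-2,2′-bipyridine, occurs at the less hindered furan α-position C15 and gives the furyl boronate F5. NaBO3·4H2O in THF/H2O oxidises the C–B bond to the 2-hydroxyfuran, which tautomerises to the conjugated butenolide and comes back to the route at 19.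

**Further compounds**

F1 | step 5 | 19-nor-15,16-epoxylabda-8(17),13(16),14-trien-3-one (4β-methyl) | C=C1CC[C@H]2[C@@](C)(CCC(=O)[C@@H]2C)[C@@H]1CCc1ccoc1
F2 | step 5 | 3-(trimethylsilyloxy)-19-nor-15,16-epoxylabda-3,8(17),13(16),14-tetraene | C=C1CC[C@H]2[C@@](C)(CCC(O[Si](C)(C)C)=C2C)[C@@H]1CCc1ccoc1
F3 | step 5 | 18-hydroxy-15,16-epoxylabda-8(17),13(16),14-trien-3-one | C=C1CC[C@H]2[C@@](C)(CCC(=O)[C@]2(C)CO)[C@@H]1CCc1ccoc1
F4 | step 8 | 3α-{2-[bis(2,2,2-trifluoroethoxy)phosphoryl]propanoyloxy}-2β,18-bis(tert-butyldimethylsilyloxy)-15,16-epoxylabda-8(17),13(16),14-triene | C=C1CC[C@H]2[C@@](C)(C[C@H](O[Si](C)(C)C(C)(C)C)[C@@H](OC(=O)C(C)P(=O)(OCC(F)(F)F)OCC(F)(F)F)[C@]2(C)CO[Si](C)(C)C(C)(C)C)[C@@H]1CCc1ccoc1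
F5 | step 9 | 15-(pinacolatoboryl) derivative of 16 (boron on the furan α-carbon remote from the side chain) | C=C1CC[C@H]2[C@@](C)(C[C@H](O[Si](C)(C)C(C)(C)C)[C@@H](OC(=O)/C(C)=C\C)[C@]2(C)CO[Si](C)(C)C(C)(C)C)[C@@H]1CCc1cc(B2OC(C)(C)C(C)(C)O2)oc1
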